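The 2-pyranone ring is disconnected at O1–C6. In the target, C6 carries both O1 and the phenyl group, and C5=C6 is conjugated to the oxygenated C4. C4–C5–C6 is therefore read as a phenyl ynone and O1–C2(=O) as a tert-butyl ester. A cationic gold(I) catalyst closes this one bond in a 6-endo-dig cyclisation, expels isobutene and delivers the 4-hydroxy-2-pyranone with the C3 1,1-dimethylallyl group already in place. The precursor is a tert-butyl β-keto ester with that group on its α-carbon and a phenylethynyl ketone, made by aldol addition and oxidation. Acylation of O4 and desilylation finish the target.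

Key step: step 4

Remark: the target has no stereocentre and no stereogenic double bond, so it is one achiral compound and no enantiocontrol is needed; the atom balance holds, since 6 (C20H24O3) = 7 (C16H16O3) + isobutene, and 7 + C5H8O2 = target (C21H24O5).

Step 1
Reactants: 1 3,3-dimethylpent-4-enoic acid
Product: 2 tert-butyl 3,3-dimethylpent-4-enoate
Conditions: t-BuOC(=NH)CCl3 (2 equiv), BF3·OEt2 (cat.), CH2Cl2/cyclohexane, rt
Reagents that add atoms: tert-butyl 2,2,2-trichloroacetimidate, CC(C)(C)OC(=N)C(Cl)(Cl)Cl
Why: Acid-catalysed tert-butylation of a carboxylic acid by a trichloroacetimidate should give the ester under conditions too mild to protonate the vinyl group or lactonise the acid.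

Step 2
Reactants: 2 tert-butyl 3,3-dimethylpent-4-enoate; 3 3-phenylprop-2-ynal
Product: 5 tert-butyl 3-hydroxy-2-(2-methylbut-3-en-2-yl)-5-phenylpent-4-ynoate, via lithium ester enolate 4 (not isolated)
Conditions: LDA (commercial solution, 1.1 equiv), THF, −78 °C; then 3, −78 °C; AcOH/THF quench at −78 °C
Reagents that add atoms: none
Why: Kinetic deprotonation of the tert-butyl ester and aldol addition of the lithium enolate to the unhindered, non-enolisable ynal should be fast at −78 °C and avoids the conjugate addition that an ynoyl acyl donor would invite with this crowded enolate; the two new stereocentres (C2, C3) form without control as a racemic syn/anti mixture, which is harmless because C3 is oxidised in step 3 and C2 becomes trigonal in step 4.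

Step 3
Reactants: 5 tert-butyl 3-hydroxy-2-(2-methylbut-3-en-2-yl)-5-phenylpent-4-ynoate
Product: 6 tert-butyl 2-(2-methylbut-3-en-2-yl)-3-oxo-5-phenylpent-4-ynoate
Conditions: Dess–Martin periodinane (1.3 equiv), CH2Cl2, 0 °C → rt; Na2S2O3/NaHCO3 work-up
Reagents that add atoms: none
Why: Dess–Martin oxidation should convert the propargylic carbinol to the ynone without base, leaving the vinyl group, the tert-butyl ester and the retro-Claisen-prone β-keto ester intact, and it merges the syn/anti pair into one racemic compound.

Step 4
Reactants: 6 tert-butyl 2-(2-methylbut-3-en-2-yl)-3-oxo-5-phenylpent-4-ynoate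
Product: 7 4-hydroxy-3-(2-methylbut-3-en-2-yl)-6-phenyl-2H-pyran-2-one
Conditions: (SPhos)AuNTf2 (5 mol %), MeNO2/AcOH (4:1), rt
Reagents that add atoms: none
Why: The cationic gold(I) centre binds the ynone alkyne of 6 and the ester carbonyl oxygen attacks the phenyl-bearing alkyne carbon anti to gold, forming O1–C6 and a vinyl-gold tert-butoxy oxocarbenium ion that fragments with loss of isobutene; protodeauration at C5 and enolisation of the C4 ketone should then give the 4-hydroxy-2-pyranone 7. The closest known reaction type is the gold(I)-catalysed cycloisomerisation of tert-butyl 3-oxoalk-4-ynoates to 4-hydroxy-2-pyranones. The single ring closes in the 6-endo-dig mode. No stereocentre is created, and the α-stereocentre of racemic 6 disappears as it becomes the trigonal C3. The step needs 6-endo O-attack to win over 5-exo-dig closure and over 1,6-enyne cycloisomerisation with the vinyl group: the ketone and the phenyl group polarise the gold-bound alkyne so that its aryl-bearing carbon is the electrophilic site, the 1,3-dicarbonyl unit holds the ester oxygen within reach, and an electron-poor alkyne is a poor partner for an unactivated monosubstituted alkene. The medium contains no base, so retro-Claisen cleavage of the hindered β-keto ester and isomerisation of the allylic quaternary group should not occur.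

Step 5
Reactants: 8 3-hydroxy-3-methylbutanoic acid
Product: 9 triethylsilyl 3-methyl-3-[(triethylsilyl)oxy]butanoate
Conditions: TESOTf (2.2 equiv), 2,6-lutidine (3 equiv), CH2Cl2, −78 → 0 °C; pentane trituration, filtration, Kugelrohr distillation (no aqueous work-up)
Reagents that add atoms: triethylsilyl trifluoromethanesulfonate, CC[Si](CC)(CC)OS(=O)(=O)C(F)(F)F
Why: A silyl triflate with a hindered pyridine base should silylate both the carboxylic acid and the tertiary alcohol, the silyl ester then serving as a latent acid chloride.

Step 6
Reactants: 9 triethylsilyl 3-methyl-3-[(triethylsilyl)oxy]butanoate; 7 4-hydroxy-3-(2-methylbut-3-en-2-yl)-6-phenyl-2H-pyran-2-one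
Product: 11 3-(2-methylbut-3-en-2-yl)-2-oxo-6-phenyl-2H-pyran-4-yl 3-methyl-3-[(triethylsilyl)oxy]butanoate, via silyloxy acid chloride 10 (not isolated)
Conditions: 9, (COCl)2 (1.05 equiv), DMF (cat.), CH2Cl2, 0 °C → rt; volatiles (incl. Et3SiCl) removed in vacuo; then 7, Et3N (1.5 equiv), CH2Cl2, −20 → 0 °C
Reagents that add atoms: none
Why: A trialkylsilyl ester is converted by oxalyl chloride/cat. DMF (Vilsmeier activation) into the acid chloride without release of HCl, so the tertiary silyl ether should survive, and the triethylammonium salt of the acidic 4-hydroxypyranone is then O-acylated by the acid chloride, C-acylation at C3 being excluded because that carbon is fully substituted.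

Step 7
Reactants: 11 3-(2-methylbut-3-en-2-yl)-2-oxo-6-phenyl-2H-pyran-4-yl 3-methyl-3-[(triethylsilyl)oxy]butanoate
Product: 12 3-(2-methylbut-3-en-2-yl)-2-oxo-6-phenyl-2H-pyran-4-yl 3-hydroxy-3-methylbutanoate
Conditions: HF·pyridine, THF, 0 °C → rt; pH 7 buffer work-up
Reagents that add atoms: none
Why: Acidic fluoride should cleave the tertiary triethylsilyl ether through Si–F bond formation, and the non-basic medium avoids the alkoxide that could destroy the activated enol ester by β-lactonisation or acyl cleavage.

Compound list
1 | 3,3-dimethylpent-4-enoic acid | C=CC(C)(C)CC(=O)O | starting material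
2 | tert-butyl 3,3-dimethylpent-4-enoate | C=CC(C)(C)CC(=O)OC(C)(C)C | intermediate
3 | 3-phenylprop-2-ynal | O=CC#Cc1ccccc1 | starting material
4 | lithium enolate of 2, lithium 1-tert-butoxy-3,3-dimethylpenta-1,4-dien-1-olate (not isolated; enolate geometry undefined and without consequence) | C=CC(C)(C)C=C(O[Li])OC(C)(C)C | intermediate
5 | tert-butyl 3-hydroxy-2-(2-methylbut-3-en-2-yl)-5-phenylpent-4-ynoate (racemic, syn/anti mixture at C2/C3) | C=CC(C)(C)C(C(=O)OC(C)(C)C)C(O)C#Cc1ccccc1 | intermediate
6 | tert-butyl 2-(2-methylbut-3-en-2-yl)-3-oxo-5-phenylpent-4-ynoate (racemic) | C=CC(C)(C)C(C(=O)OC(C)(C)C)C(=O)C#Cc1ccccc1 | intermediate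
7 | 4-hydroxy-3-(2-methylbut-3-en-2-yl)-6-phenyl-2H-pyran-2-one | C=CC(C)(C)c1c(O)cc(-c2ccccc2)oc1=O | intermediate
8 | 3-hydroxy-3-methylbutanoic acid | CC(C)(O)CC(=O)O | starting material
9 | triethylsilyl 3-methyl-3-[(triethylsilyl)oxy]butanoate | CC[Si](CC)(CC)OC(=O)CC(C)(C)O[Si](CC)(CC)CC | intermediate
10 | 3-methyl-3-[(triethylsilyl)oxy]butanoyl chloride (not isolated) | CC[Si](CC)(CC)OC(C)(C)CC(=O)Cl | intermediate
11 | 3-(2-methylbut-3-en-2-yl)-2-oxo-6-phenyl-2H-pyran-4-yl 3-methyl-3-[(triethylsilyl)oxy]butanoate | C=CC(C)(C)c1c(OC(=O)CC(C)(C)O[Si](CC)(CC)CC)cc(-c2ccccc2)oc1=O | intermediate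
12 | 3-(2-methylbut-3-en-2-yl)-2-oxo-6-phenyl-2H-pyran-4-yl 3-hydroxy-3-methylbutanoate (achiral) | C=CC(C)(C)c1c(OC(=O)CC(C)(C)O)cc(-c2ccccc2)oc1=O | target

Total step count: 7
Longest linear sequence: 6 (steps 1, 2, 3, 4, 6, 7); step 5 is a one-step branch that joins at step 6.

Steps most likely to fail

1. Step 4. The gold-activated alkyne may be diverted into cycloisomerisation with the pendant vinyl group or into 5-exo closure, or ring closure may stall at the crowded α-carbon. The fallback sets out from 6 and returns at 7 without a π-acid. Pyrrolidine is added in conjugate fashion to the ynone (EtOH, rt) to give the enaminone tert-butyl 2-(2-methylbut-3-en-2-yl)-3-oxo-5-phenyl-5-(pyrrolidin-1-yl)pent-4-enoate F1. Aqueous oxalic acid/THF hydrolyses it to the 1,3,5-tricarbonyl compound tert-butyl 2-(2-methylbut-3-en-2-yl)-3,5-dioxo-5-phenylpentanoate F2. Heating F2 in toluene at 110 °C should close the lactone with loss of tert-butanol (classical tricarbonyl-to-pyranone lactonisation) and give 7.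

2. Step 6. Acylation at O4 may be slow next to the quaternary substituent, the acid chloride may lose its β-silyloxy group by elimination, or the acyl group may end up on O2. The fallback sets out from 9 and returns at 11 with a different acyl donor. The silyl ester of 9 is hydrolysed selectively (THF/H2O, cat. K2CO3, 0 °C, then pH 5 buffer) to 3-methyl-3-[(triethylsilyl)oxy]butanoic acid F3. Yamaguchi activation (2,4,6-trichlorobenzoyl chloride, Et3N, toluene) gives the mixed anhydride 3-methyl-3-[(triethylsilyl)oxy]butanoic 2,4,6-trichlorobenzoic anhydride F4. With 7 and DMAP, F4 should transfer the acyl group to O4 through the acylpyridinium ion, so no Vilsmeier conditions or free acid chloride are involved.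

3. Step 7. The activated enol ester may be cleaved by fluoride or water, or the tertiary alcohol may eliminate, while the silyl ether is removed. The fallback sets out from 7 and returns at 12 with no protecting group. Unprotected acid 8 is coupled directly with 7 (EDC·HCl, DMAP cat., CH2Cl2, 0 °C), relying on the tertiary hydroxyl being too hindered to compete as acyl acceptor. No new compound is made (F0).

Further compounds
F1 | step 4 | tert-butyl 2-(2-methylbut-3-en-2-yl)-3-oxo-5-phenyl-5-(pyrrolidin-1-yl)pent-4-enoate (enaminone geometry undefined) | C=CC(C)(C)C(C(=O)OC(C)(C)C)C(=O)C=C(N1CCCC1)c1ccccc1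
F2 | step 4 | tert-butyl 2-(2-methylbut-3-en-2-yl)-3,5-dioxo-5-phenylpentanoate | C=CC(C)(C)C(C(=O)OC(C)(C)C)C(=O)CC(=O)c1ccccc1
F3 | step 6 | 3-methyl-3-[(triethylsilyl)oxy]butanoic acid | CC[Si](CC)(CC)OC(C)(C)CC(=O)O
F4 | step 6 | 3-methyl-3-[(triethylsilyl)oxy]butanoic 2,4,6-trichlorobenzoic anhydride | CC[Si](CC)(CC)OC(C)(C)CC(=O)OC(=O)c1c(Cl)cc(Cl)cc1Cl
F0 | step 7 | none | none
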